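**Plan**

- Oxane numbering: O1, C2 (acrylic acid), C3, C4, C5 (side chain C1′–C13′), C6. The retrosynthesis cuts the C–CO2H bond (back to a C2 ethynyl group), then O1–C6 (ring opened to a C6 alcohol and a C2 silyl ether), then C5–C6 and C4–C5.
- Enabling feature: C5 is a ring CH flanked by three methylene carbons (C4, C6, C1′), the pattern left by two consecutive boronic ester homologations at one carbon.
- Forward: farnesol and tert-butyl acetate give the C16 carbamate (C5 plus C1′–C13′); TIPS-acetylene and acrolein give the (R)-C2–C4 pinacol boronate carrying the masked acrylate.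
- One flask joins C4–C5 (lithiation–borylation) and C5–C6 (chloromethyl insertion) without closing a ring. Boronate oxidation, mesylation and fluoride-triggered O1–C6 etherification then form the only ring, and alkyne hydrocarboxylation completes the acid.
- Stereochemistry: C2 (R) comes from lipase resolution and its C–O bond is never broken afterwards. C5 (R) comes from (−)-sparteine-directed lithiation and two stereospecific 1,2-boron shifts. Together they give the cis-2,5-oxane.

Key step: step 10

Assumption: the lipase is taken to follow the usual size rule for secondary alcohols (silylethynyl as the large group, vinyl as the medium one), so the (R)-alcohol is the enantiomer acylated; the sense would be confirmed by Mosher ester analysis before material is carried forward.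

**Route**

Step 1
Reactants: 1 (2E,6E)-farnesol
Product: 2 (2E,6E)-farnesyl bromide
Conditions: PBr3 (0.4 equiv), Et2O, −10 → 0 °C; used without storage
Reagents that add atoms: phosphorus tribromide, BrP(Br)Br
Why: Conversion of a primary allylic alcohol to the bromide (SN2 on the phosphite ester) at low temperature should keep the 2E geometry and avoid allylic transposition.

Step 2
Reactants: 2 (2E,6E)-farnesyl bromide; 3 tert-butyl acetate
Product: 4 tert-butyl (4E,8E)-5,9,13-trimethyltetradeca-4,8,12-trienoate
Conditions: 3, LDA, THF, −78 °C; then 2, −78 → 0 °C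
Reagents that add atoms: none
Why: Ester enolate alkylation, in which the lithium enolate of the hindered tert-butyl ester displaces the primary allylic bromide by SN2 and supplies the two carbons that become C5 and C1′.

Step 3
Reactants: 4 tert-butyl (4E,8E)-5,9,13-trimethyltetradeca-4,8,12-trienoate
Product: 5 (4E,8E)-5,9,13-trimethyltetradeca-4,8,12-trien-1-ol
Conditions: LiAlH4, THF, 0 °C → rt
Reagents that add atoms: none
Why: Hydride reduction of an ester to the primary alcohol, to which the isolated trisubstituted alkenes are inert.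

Step 4
Reactants: 5 (4E,8E)-5,9,13-trimethyltetradeca-4,8,12-trien-1-ol
Product: 6 (4E,8E)-5,9,13-trimethyltetradeca-4,8,12-trien-1-yl N,N-diisopropylcarbamate
Conditions: i-Pr2NCOCl, Et3N, CH2Cl2, reflux
Reagents that add atoms: N,N-diisopropylcarbamoyl chloride, CC(C)N(C(C)C)C(Cl)=O
Why: O-Carbamoylation of the primary alcohol installs the group that later directs α-lithiation at C5 and then acts as the leaving group.

Step 5
Reactants: 7 (triisopropylsilyl)acetylene; 8 acrolein
Product: 9 rac-5-(triisopropylsilyl)pent-1-en-4-yn-3-ol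
Conditions: 7, n-BuLi, THF, −78 °C; then 8, −78 → 0 °C; H2O quench
Reagents that add atoms: none
Why: Acetylide addition to an aldehyde, the hard lithium acetylide adding 1,2 to acrolein rather than in conjugate fashion.

Step 6
Reactants: 9 rac-5-(triisopropylsilyl)pent-1-en-4-yn-3-ol
Product: 10 (3R)-5-(triisopropylsilyl)pent-1-en-4-yn-3-yl acetate
Conditions: Amano lipase AK, vinyl acetate, hexane, 4 Å MS, rt, stopped near half conversion; chromatographic separation from the unreacted (S)-alcohol
Reagents that add atoms: vinyl acetate, C=COC(C)=O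
Why: Lipase-catalysed kinetic resolution by irreversible transesterification, in which the enzyme should seat the silylethynyl rod as the large and vinyl as the medium substituent and so acylate the (R)-alcohol selectively, which fixes C2.

Step 7
Reactants: 10 (3R)-5-(triisopropylsilyl)pent-1-en-4-yn-3-yl acetate
Product: 11 (3R)-5-(triisopropylsilyl)pent-1-en-4-yn-3-ol
Conditions: K2CO3 (cat.), MeOH, 0 °C → rt
Reagents that add atoms: none
Why: Base-catalysed transesterification (methanolysis) removes the acetate without breaking the C–O bond at the stereocentre, and a TIPS-alkyne is stable to K2CO3/MeOH.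

Step 8
Reactants: 11 (3R)-5-(triisopropylsilyl)pent-1-en-4-yn-3-ol
Product: 12 triethyl{[(3R)-5-(triisopropylsilyl)pent-1-en-4-yn-3-yl]oxy}silane
Conditions: TESCl, imidazole, CH2Cl2, 0 °C → rt
Reagents that add atoms: chlorotriethylsilane, CC[Si](Cl)(CC)CC
Why: Silyl ether formation gives a C2 protecting group that tolerates organolithium and perborate conditions and is later removed by fluoride together with the alkyne silyl group.

Step 9
Reactants: 12 triethyl{[(3R)-5-(triisopropylsilyl)pent-1-en-4-yn-3-yl]oxy}silane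
Product: 13 2-[(3R)-3-(triethylsilyloxy)-5-(triisopropylsilyl)pent-4-yn-1-yl]-4,4,5,5-tetramethyl-1,3,2-dioxaborolane
Conditions: HBpin, [Ir(cod)Cl]2 (1.5 mol %), dppm (3 mol %), CH2Cl2, rt
Reagents that add atoms: pinacolborane, CC1(C)OBOC1(C)C
Why: Iridium-catalysed anti-Markovnikov hydroboration of a terminal alkene places boron on the terminal carbon (C4), and the TIPS-shielded internal alkyne should not react.

Step 10
Reactants: 6 (4E,8E)-5,9,13-trimethyltetradeca-4,8,12-trien-1-yl N,N-diisopropylcarbamate; 13 2-[(3R)-3-(triethylsilyloxy)-5-(triisopropylsilyl)pent-4-yn-1-yl]-4,4,5,5-tetramethyl-1,3,2-dioxaborolane; 14 bromochloromethane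
Product: 17 2-[(2R,5R)-2-[(3E,7E)-4,8,12-trimethyltrideca-3,7,11-trien-1-yl]-5-(triethylsilyloxy)-7-(triisopropylsilyl)hept-6-yn-1-yl]-4,4,5,5-tetramethyl-1,3,2-dioxaborolane, via (S)-α-lithiated carbamate 15 (not isolated), via secondary boronate 16 (not isolated)
Conditions: 6 (1.3 equiv), s-BuLi, (−)-sparteine, Et2O, −78 °C, 5 h; 13 (1.0 equiv) in Et2O, −78 °C, 1 h, then reflux, 16 h; cool to −78 °C, THF, 14 (3 equiv), n-BuLi (2.5 equiv), −78 °C → rt
Reagents that add atoms: none
Why: s-BuLi/(−)-sparteine removes the pro-S proton at C5 next to the carbamate oxygen to give the configurationally stable (S)-α-oxyalkyllithium 15, which adds to the boron of 13 with retention, and on warming the C4 alkyl group migrates from boron to C5 anti to the departing carbamate (inversion at C5) to form C4–C5 in the (R)-boronate 16. Chloromethyllithium made in the same flask from 14 and n-BuLi then forms a second ate complex, and C5 migrates to the CH2 group with retention as chloride leaves (Matteson homologation), which forms C5–C6. The closest known reaction type is the lithiation–borylation of primary N,N-diisopropylcarbamates with pinacol boronates followed by chloromethyl homologation. No ring is formed. The one new stereocentre (C5, R) is set by the chiral diamine alone, the remote C2 centre playing no part, and both 1,2-shifts are stereospecific. The step needs C5–H removal to outrun allylic metallation of the triene and attack at boron to outrun any other site of 13: the carbamate carbonyl pre-complexes the base so that deprotonation at −78 °C is directed to C5, and 13 offers only silyl-protected oxygen and a TIPS-capped alkyne besides boron.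

Step 11
Reactants: 17 2-[(2R,5R)-2-[(3E,7E)-4,8,12-trimethyltrideca-3,7,11-trien-1-yl]-5-(triethylsilyloxy)-7-(triisopropylsilyl)hept-6-yn-1-yl]-4,4,5,5-tetramethyl-1,3,2-dioxaborolane
Product: 18 (2R,5R)-2-[(3E,7E)-4,8,12-trimethyltrideca-3,7,11-trien-1-yl]-5-(triethylsilyloxy)-7-(triisopropylsilyl)hept-6-yn-1-ol
Conditions: NaBO3·4H2O, THF/H2O (1:1), rt
Reagents that add atoms: sodium perborate, [Na+].[O-]OB=O
Why: Boronate oxidation (1,2-shift of the C6 methylene from boron to oxygen) should give the primary alcohol under mild conditions that leave the alkenes, the TES ether and the silylalkyne untouched.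

Step 12
Reactants: 18 (2R,5R)-2-[(3E,7E)-4,8,12-trimethyltrideca-3,7,11-trien-1-yl]-5-(triethylsilyloxy)-7-(triisopropylsilyl)hept-6-yn-1-ol
Product: 19 (2R,5R)-2-[(3E,7E)-4,8,12-trimethyltrideca-3,7,11-trien-1-yl]-5-(triethylsilyloxy)-7-(triisopropylsilyl)hept-6-yn-1-yl methanesulfonate
Conditions: MsCl, Et3N, CH2Cl2, 0 °C
Reagents that add atoms: methanesulfonyl chloride, CS(=O)(=O)Cl
Why: Sulfonylation of the only free hydroxyl (mesylate formation) places the leaving group unambiguously on C6.

Step 13
Reactants: 19 (2R,5R)-2-[(3E,7E)-4,8,12-trimethyltrideca-3,7,11-trien-1-yl]-5-(triethylsilyloxy)-7-(triisopropylsilyl)hept-6-yn-1-yl methanesulfonate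
Product: 21 (2R,5R)-2-ethynyl-5-[(3E,7E)-4,8,12-trimethyltrideca-3,7,11-trien-1-yl]oxane, via C2-hydroxy mesylate 20 (not isolated)
Conditions: TBAF (1 M in THF, 3.5 equiv), THF, 0 °C → rt (40 °C if ring closure lags)
Reagents that add atoms: none
Why: Fluoride cleaves the TES ether and the alkynyl C–Si bond, and the freed C2 alkoxide closes O1–C6 by intramolecular Williamson etherification (6-exo-tet SN2 at the primary mesylate, expected to be faster than intermolecular fluoride displacement), so C2 keeps its configuration because oxygen is the nucleophile.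

Step 14
Reactants: 21 (2R,5R)-2-ethynyl-5-[(3E,7E)-4,8,12-trimethyltrideca-3,7,11-trien-1-yl]oxane; 22 formic acid
Product: 23 rhopaloic acid B, 2-[(2R,5R)-5-[(3E,7E)-4,8,12-trimethyltrideca-3,7,11-trien-1-yl]oxan-2-yl]prop-2-enoic acid
Conditions: Pd(OAc)2 (5 mol %), Xantphos (10 mol %), 22 (2 equiv), Ac2O (20 mol %), toluene, 80 °C
Reagents that add atoms: none
Why: Palladium-catalysed Markovnikov hydrocarboxylation of a terminal alkyne with formic acid as the CO and hydride source, in which hydropalladation puts Pd on the internal carbon and carbonylation then gives the α-substituted acrylic acid without touching a stereocentre.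

**Compound list**

1 | (2E,6E)-farnesol | OC/C=C(\C)CC/C=C(\C)CCC=C(C)C | starting material
2 | (2E,6E)-farnesyl bromide | BrC/C=C(\C)CC/C=C(\C)CCC=C(C)C | intermediate
3 | tert-butyl acetate | CC(=O)OC(C)(C)C | starting material
4 | tert-butyl (4E,8E)-5,9,13-trimethyltetradeca-4,8,12-trienoate | CC(C)(C)OC(=O)CC/C=C(\C)CC/C=C(\C)CCC=C(C)C | intermediate
5 | (4E,8E)-5,9,13-trimethyltetradeca-4,8,12-trien-1-ol | OCCC/C=C(\C)CC/C=C(\C)CCC=C(C)C | intermediate
6 | (4E,8E)-5,9,13-trimethyltetradeca-4,8,12-trien-1-yl N,N-diisopropylcarbamate | CC(C)N(C(C)C)C(=O)OCCC/C=C(\C)CC/C=C(\C)CCC=C(C)C | intermediate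
7 | (triisopropylsilyl)acetylene | C#C[Si](C(C)C)(C(C)C)C(C)C | starting material
8 | acrolein | C=CC=O | starting material
9 | rac-5-(triisopropylsilyl)pent-1-en-4-yn-3-ol | C=CC(O)C#C[Si](C(C)C)(C(C)C)C(C)C | intermediate
10 | (3R)-5-(triisopropylsilyl)pent-1-en-4-yn-3-yl acetate | C=C[C@@H](OC(C)=O)C#C[Si](C(C)C)(C(C)C)C(C)C | intermediate
11 | (3R)-5-(triisopropylsilyl)pent-1-en-4-yn-3-ol | C=C[C@@H](O)C#C[Si](C(C)C)(C(C)C)C(C)C | intermediate
12 | triethyl{[(3R)-5-(triisopropylsilyl)pent-1-en-4-yn-3-yl]oxy}silane | C=C[C@@H](O[Si](CC)(CC)CC)C#C[Si](C(C)C)(C(C)C)C(C)C | intermediate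
13 | 2-[(3R)-3-(triethylsilyloxy)-5-(triisopropylsilyl)pent-4-yn-1-yl]-4,4,5,5-tetramethyl-1,3,2-dioxaborolane | CC1(C)OB(CC[C@@H](O[Si](CC)(CC)CC)C#C[Si](C(C)C)(C(C)C)C(C)C)OC1(C)C | intermediate
14 | bromochloromethane | ClCBr | starting material
15 | (1S,4E,8E)-1-lithio-5,9,13-trimethyltetradeca-4,8,12-trien-1-yl N,N-diisopropylcarbamate, as its (−)-sparteine complex | CC(C)N(C(C)C)C(=O)O[C@@H]([Li])CC/C=C(\C)CC/C=C(\C)CCC=C(C)C | intermediate
16 | 2-[(3R,6R,9E,13E)-10,14,18-trimethyl-3-(triethylsilyloxy)-1-(triisopropylsilyl)nonadeca-9,13,17-trien-1-yn-6-yl]-4,4,5,5-tetramethyl-1,3,2-dioxaborolane | CC1(C)OB([C@H](CC/C=C(\C)CC/C=C(\C)CCC=C(C)C)CC[C@@H](O[Si](CC)(CC)CC)C#C[Si](C(C)C)(C(C)C)C(C)C)OC1(C)C | intermediate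
17 | 2-[(2R,5R)-2-[(3E,7E)-4,8,12-trimethyltrideca-3,7,11-trien-1-yl]-5-(triethylsilyloxy)-7-(triisopropylsilyl)hept-6-yn-1-yl]-4,4,5,5-tetramethyl-1,3,2-dioxaborolane | CC1(C)OB(C[C@H](CC/C=C(\C)CC/C=C(\C)CCC=C(C)C)CC[C@@H](O[Si](CC)(CC)CC)C#C[Si](C(C)C)(C(C)C)C(C)C)OC1(C)C | intermediate
18 | (2R,5R)-2-[(3E,7E)-4,8,12-trimethyltrideca-3,7,11-trien-1-yl]-5-(triethylsilyloxy)-7-(triisopropylsilyl)hept-6-yn-1-ol | OC[C@H](CC/C=C(\C)CC/C=C(\C)CCC=C(C)C)CC[C@@H](O[Si](CC)(CC)CC)C#C[Si](C(C)C)(C(C)C)C(C)C | intermediate
19 | (2R,5R)-2-[(3E,7E)-4,8,12-trimethyltrideca-3,7,11-trien-1-yl]-5-(triethylsilyloxy)-7-(triisopropylsilyl)hept-6-yn-1-yl methanesulfonate | CS(=O)(=O)OC[C@H](CC/C=C(\C)CC/C=C(\C)CCC=C(C)C)CC[C@@H](O[Si](CC)(CC)CC)C#C[Si](C(C)C)(C(C)C)C(C)C | intermediate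
20 | (2R,5R)-5-hydroxy-2-[(3E,7E)-4,8,12-trimethyltrideca-3,7,11-trien-1-yl]-7-(triisopropylsilyl)hept-6-yn-1-yl methanesulfonate | CS(=O)(=O)OC[C@H](CC/C=C(\C)CC/C=C(\C)CCC=C(C)C)CC[C@@H](O)C#C[Si](C(C)C)(C(C)C)C(C)C | intermediate
21 | (2R,5R)-2-ethynyl-5-[(3E,7E)-4,8,12-trimethyltrideca-3,7,11-trien-1-yl]oxane | C#C[C@H]1CC[C@@H](CC/C=C(\C)CC/C=C(\C)CCC=C(C)C)CO1 | intermediate
22 | formic acid | OC=O | starting material
23 | rhopaloic acid B, 2-[(2R,5R)-5-[(3E,7E)-4,8,12-trimethyltrideca-3,7,11-trien-1-yl]oxan-2-yl]prop-2-enoic acid | C=C(C(=O)O)[C@H]1CC[C@@H](CC/C=C(\C)CC/C=C(\C)CCC=C(C)C)CO1 | target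

**Step count and risks**

Total step count: 14. Longest linear sequence: 10 steps (steps 5–14, from 7 and 8 to 23).

Steps most likely to fail:

1. Step 10. The first 1,2-metallate rearrangement may stall without a Lewis acid, allylic deprotonation of the triene may compete with C5–H removal and erode the enantiotopic selection, or leftover lithium carbamate and diamine may disturb carbenoid generation so that the chloromethyl insertion stays incomplete. Fallback: the carbenoid is generated by tin–lithium exchange and the two homologations are separated. Setting out from 6, lithiation with s-BuLi/(−)-sparteine (Et2O, −78 °C) and retentive quench with Me3SnCl give (1S,4E,8E)-5,9,13-trimethyl-1-(trimethylstannyl)tetradeca-4,8,12-trien-1-yl N,N-diisopropylcarbamate F1, which can be purified and checked for enantiopurity. Treatment of F1 with n-BuLi at −78 °C regenerates the (S)-lithiated carbamate free of diamine and excess base; 13 is added and MgBr2·OEt2 in refluxing Et2O drives the 1,2-shift. The route is rejoined at 16, which is now isolated and converted to 17 with 14/n-BuLi in THF in a separate flask.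

2. Step 14. Hydropalladation may lose regiocontrol (linear acid), or the trisubstituted alkenes may isomerise or cyclise under Pd–H and formic acid at 80 °C. Fallback: setting out from 21, molybdenum-catalysed hydrostannation (Bu3SnH, Mo(CO)3(CNt-Bu)3, THF, 55 °C), which places tin on the internal carbon of propargylic ethers, gives tributyl{1-[(2R,5R)-5-[(3E,7E)-4,8,12-trimethyltrideca-3,7,11-trien-1-yl]oxan-2-yl]ethenyl}stannane F2. Iododestannylation (I2, CH2Cl2, 0 °C) gives (2R,5R)-2-(1-iodoethenyl)-5-[(3E,7E)-4,8,12-trimethyltrideca-3,7,11-trien-1-yl]oxane F3, and palladium-catalysed hydroxycarbonylation (Pd(PPh3)4, CO 1 atm, K2CO3, THF/H2O, 50 °C) comes back to the route at 23.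

3. Step 6. Acyl transfer may be slow or unselective because the bulky TIPS group is poorly accommodated by the enzyme, or the enantiomer preference may be reversed. Fallback: setting out from 9, a Sharpless kinetic resolution (Ti(Oi-Pr)4, D-(−)-diisopropyl tartrate, t-BuOOH 0.6 equiv, 4 Å MS, CH2Cl2, −20 °C) is used instead. With this tartrate the (S)-enantiomer is the one epoxidised, to the erythro epoxy alcohol (1R)-1-[(2S)-oxiran-2-yl]-3-(triisopropylsilyl)prop-2-yn-1-ol F4, which is discarded. The unreacted (R)-alcohol is recovered directly, so the route is rejoined at 11 and step 7 is not needed.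

**Further compounds**

F1 | step 10 | (1S,4E,8E)-5,9,13-trimethyl-1-(trimethylstannyl)tetradeca-4,8,12-trien-1-yl N,N-diisopropylcarbamate | CC(C)N(C(C)C)C(=O)O[C@@H]([Sn](C)(C)C)CC/C=C(\C)CC/C=C(\C)CCC=C(C)C
F2 | step 14 | tributyl{1-[(2R,5R)-5-[(3E,7E)-4,8,12-trimethyltrideca-3,7,11-trien-1-yl]oxan-2-yl]ethenyl}stannane | C=C([Sn](CCCC)(CCCC)CCCC)[C@H]1CC[C@@H](CC/C=C(\C)CC/C=C(\C)CCC=C(C)C)CO1
F3 | step 14 | (2R,5R)-2-(1-iodoethenyl)-5-[(3E,7E)-4,8,12-trimethyltrideca-3,7,11-trien-1-yl]oxane | C=C(I)[C@H]1CC[C@@H](CC/C=C(\C)CC/C=C(\C)CCC=C(C)C)CO1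
F4 | step 6 | (1R)-1-[(2S)-oxiran-2-yl]-3-(triisopropylsilyl)prop-2-yn-1-ol | O[C@H](C#C[Si](C(C)C)(C(C)C)C(C)C)[C@@H]1CO1
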